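Each turn of the chain takes one substrate and one coupling partner and gives one product and one by-product at whatever speed it runs, so the coupling partner left is the charge less the turns made.

| flask | substrate | coupling partner | initiator | time |
|---|---|---|---|---|
| ochre | 0.039 M (fed, over 2.5 h) | 1.10 equiv | 0.5 mol% | 2.5 h |
| green | 0.039 M (fed, over 2.5 h) | 2.10 equiv | 0.5 mol% | 2.5 h |

    substrate + initiating radical → capped initiator + first chain carrier (k1 = 1.0 × 10⁵ /M/s)
    2 first chain carrier → ended chains (k2 = 3 × 10⁶ /M/s)
    substrate + second chain carrier → by-product + first chain carrier (k3 = 5.0 × 10⁵ /M/min)
    coupling partner + first chain carrier → product + second chain carrier (k4 = 5.3 × 10⁵ /M/min)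
    substrate + by-product ⇌ idle adduct, settled at all times (K5 = 20 /M)
    initiator → 2 initiating radical (k6 = 3.9 × 10⁻⁴ /min)

- percentages count the substrate that a species holds: one ended chains counts as two
- by-product is meant together with its idle adduct
- a doubled species enters its step squared and goes two at a time
- what has gone from substrate into another species counts as reacted, even if it can come back
- run time (ochre): 2.5 h

1. part of the substrate that has reacted at the end, ochre
2. part of the substrate that has reacted at the end, green
3. what raising the equivalents of coupling partner from its lowest to its highest value here does to the part of the substrate that has reacted (changes below 5 percentage points count as none) (no change / it rises / it falls)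

This ledger is my first way. With 1.10 equiv or 2.10 equiv, substrate is the limiting reagent, and the ledger allows 100 % reacted in both flasks. But it has no clock.

My second way follows one first chain carrier, X, to its fork: it meets coupling partner, B, or another X. Each initiator, N, that breaks gives two radicals and each ending step takes two X, so starting and ending balance at X_c, the square root of the decay rate of N over the ending constant: X_c = 2.06 × 10⁻⁸ M, taking N at its charge. Coupling partner then goes pseudo-first-order with 0.0109 /min, while the feed brings 2.60 × 10⁻⁴ M/min. I call b_c the break equivalents, the coupling partner left per substrate charged at which this top speed equals the feed: b_c = 0.612 equiv.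

In green the ledger leaves 1.10 equiv at the end of the feed, above b_c, so the chain keeps pace and the two ways agree. If no radical has ended, second chain carrier reaches 2.28 × 10⁻⁵ M, which holds free substrate at 0.0584 %, and c2 comes to 99.9 %.

In ochre the ledger leaves 0.100 equiv, below b_c, so the ways part and the ledger is the one that cheats. I reckon the break at 73.2 min. By this estimate coupling partner then decays to 0.265 equiv, leaving 16.5 % of the substrate unturned. The adduct balance leaves 10.0 % of the substrate charged free, and substrate in idle adduct counts as reacted, so c1 comes to 90.0 %, and the trend reads it rises.

The forecast gives 93 %, 99.8 % and it rises, holding that with ochre “the falling coupling partner makes the chain fall behind the feed”. It places that moment at about 115 min, and I place it at 73.2 min.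

The simulation gives 91.8 % for ochre and 99.9 % for green, a change of 8.1 percentage points: it rises. Ochre ends with 0.234 equiv of coupling partner, below b_c, and green ends with 1.10 equiv, above it. For the neighbour of green charged with 0.840 equiv, b_c puts the break at 34.2 min and the product at 66.7 %, and that flask ends with 66.9 % of product.

The numbers of this flask are those of an exercise; the rest is arithmetic.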